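**Strategy.** Everything rests on tracing both carbon appendages of ring A, the prenyl chain at C6 and the gem-dimethylpyran annulated across C7–C8, back to oxygen-bound C5 units: a 1,1-dimethylallyl ether at O5 and a 1,1-dimethylpropargyl ether at O7. The key step exploits the A-ring topology, in which O5 has C6 as its only free ortho carbon (C4a is a ring fusion) whereas O7 lies between C6 and C8. Staged heating delivers the allyl group to C6, then the propargyl group to C8 with oxa-6π closure, creating three bonds and the pyran in one operation. The precursor is the complete oxepine-bridged flavone carrying both tertiary ethers, assembled without protecting groups.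

Key step: step 13

Remark: the target has no stereogenic element, so no asymmetric step is needed; the stereocentres in 6, 7 and 18 are racemic and are erased on the way.
Remark: flavone numbering is used (O1, C2, C3, C4=O, C4a–C8a, B ring C1′–C6′); "oxepinoflavone" means the 4′,5′-dimethoxyflavone with the bridge C3–CH2–C(=CMe2)–O–C2′.
Remark: methyl 2,6-difluoro-4-hydroxybenzoate (15) is taken as a stocked building block. The O5 ether is made by fluoride displacement so that no hydrogen-bonded 5-hydroxyl has to be alkylated with a tertiary electrophile. The aryl enol ether is kept away from acid from step 5 onwards.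

**Step 1**
Reactants: 1 3,4-dimethoxyphenol
Product: 2 2-bromo-4,5-dimethoxyphenol
Conditions: NBS, CH2Cl2, −20 → 0 °C
Reagents that add atoms: N-bromosuccinimide, O=C1CCC(=O)N1Br
Why: Electrophilic aromatic bromination should occur at the position ortho to the hydroxyl and para to the 3-methoxy group, which is the most activated and least hindered ring carbon.

**Step 2**
Reactants: 2 2-bromo-4,5-dimethoxyphenol; 3 ethyl bromoacetate
Product: 4 ethyl 2-(2-bromo-4,5-dimethoxyphenoxy)acetate
Conditions: K2CO3, acetone, reflux
Reagents that add atoms: none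
Why: Williamson ether synthesis (SN2) of the phenoxide on a primary α-bromo ester.

**Step 3**
Reactants: 4 ethyl 2-(2-bromo-4,5-dimethoxyphenoxy)acetate; 5 acetone
Product: 6 ethyl 2-(2-bromo-4,5-dimethoxyphenoxy)-3-hydroxy-3-methylbutanoate (racemic)
Conditions: LDA, THF, −78 °C; then acetone, −78 °C; aq. NH4Cl
Reagents that add atoms: none
Why: Aldol addition of the lithium ester enolate to acetone at low temperature; the new stereocentre is formed racemic and is removed in step 4.

**Step 4**
Reactants: 6 ethyl 2-(2-bromo-4,5-dimethoxyphenoxy)-3-hydroxy-3-methylbutanoate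
Product: 8 ethyl 2-(2-bromo-4,5-dimethoxyphenoxy)-3-methylbut-2-enoate, via tertiary mesylate 7 (not isolated)
Conditions: MsCl, Et3N, CH2Cl2, 0 °C; then DBU, rt
Reagents that add atoms: none
Why: Sulfene mesylation of the tertiary alcohol followed by E1cB elimination through the ester enolate should place the double bond at the oxygen-bearing carbon (conjugated, tetrasubstituted) and avoids a free tertiary cation that could alkylate the electron-rich arene.

**Step 5**
Reactants: 8 ethyl 2-(2-bromo-4,5-dimethoxyphenoxy)-3-methylbut-2-enoate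
Product: 9 2-(2-bromo-4,5-dimethoxyphenoxy)-3-methylbut-2-en-1-ol
Conditions: DIBAL-H (2.2 equiv), CH2Cl2, −78 → −20 °C; Rochelle salt
Reagents that add atoms: none
Why: 1,2-Reduction of the α,β-unsaturated ester to the allylic alcohol by DIBAL-H, with the aryl bromide inert and a neutral work-up to spare the now electron-rich enol ether.

**Step 6**
Reactants: 9 2-(2-bromo-4,5-dimethoxyphenoxy)-3-methylbut-2-en-1-ol
Product: 10 1-bromo-2-[(1-bromo-3-methylbut-2-en-2-yl)oxy]-4,5-dimethoxybenzene
Conditions: CBr4, PPh3, 2,6-lutidine, CH2Cl2, 0 °C; used crude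
Reagents that add atoms: carbon tetrabromide, BrC(Br)(Br)Br
Why: Appel bromination of a primary allylic alcohol under non-acidic conditions, which the enol ether should tolerate.

**Step 7**
Reactants: 10 1-bromo-2-[(1-bromo-3-methylbut-2-en-2-yl)oxy]-4,5-dimethoxybenzene; 11 N-methoxy-N-methylacetamide
Product: 12 4-(2-bromo-4,5-dimethoxyphenoxy)-N-methoxy-N,5-dimethylhex-4-enamide
Conditions: 11, LDA, THF, −78 °C; then 10, −78 → −30 °C
Reagents that add atoms: none
Why: SN2 C-alkylation of the lithium amide enolate by the primary allylic bromide, attack at the unhindered CH2 terminus being preferred over SN2′ at the CMe2 end.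

**Step 8**
Reactants: 12 4-(2-bromo-4,5-dimethoxyphenoxy)-N-methoxy-N,5-dimethylhex-4-enamide
Product: 14 7,8-dimethoxy-2-(propan-2-ylidene)-3,4-dihydro-1-benzoxepin-5(2H)-one, via aryllithium 13 (not isolated)
Conditions: t-BuLi (2.1 equiv), THF, −78 → 0 °C; aq. NH4Cl
Reagents that add atoms: none
Why: Parham cyclisation, in which fast bromine–lithium exchange is followed by 7-exo addition of the aryllithium to the Weinreb amide, whose chelated adduct releases the ketone only on quench.

**Step 9**
Reactants: 15 methyl 2,6-difluoro-4-hydroxybenzoate; 16 3-chloro-3-methylbut-1-yne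
Product: 17 methyl 2,6-difluoro-4-[(2-methylbut-3-yn-2-yl)oxy]benzoate
Conditions: CuCl2·2H2O (cat.), DBU, MeCN, 0 °C
Reagents that add atoms: none
Why: Copper-catalysed propargylation of an acidic, unhindered phenol by the tertiary propargyl chloride, the standard entry to aryl 1,1-dimethylpropargyl ethers.

**Step 10**
Reactants: 14 7,8-dimethoxy-2-(propan-2-ylidene)-3,4-dihydro-1-benzoxepin-5(2H)-one; 17 methyl 2,6-difluoro-4-[(2-methylbut-3-yn-2-yl)oxy]benzoate
Product: 18 4-{2,6-difluoro-4-[(2-methylbut-3-yn-2-yl)oxy]benzoyl}-7,8-dimethoxy-2-(propan-2-ylidene)-3,4-dihydro-1-benzoxepin-5(2H)-one (racemic, in equilibrium with its enol)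
Conditions: 14, LiHMDS (2.5 equiv), THF, −78 °C; then 17, −78 °C → rt; aq. NH4Cl
Reagents that add atoms: none
Why: Crossed Claisen condensation of the ketone enolate (C4 is the only enolisable position) with the fluorine-activated benzoate, driven by formation of the stable diketonate, which also makes C-acylation the thermodynamic outcome.

**Step 11**
Reactants: 18 4-{2,6-difluoro-4-[(2-methylbut-3-yn-2-yl)oxy]benzoyl}-7,8-dimethoxy-2-(propan-2-ylidene)-3,4-dihydro-1-benzoxepin-5(2H)-one
Product: 19 5-fluoro-7-[(2-methylbut-3-yn-2-yl)oxy] oxepinoflavone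
Conditions: K2CO3, DMF, 80 °C
Reagents that add atoms: none
Why: Intramolecular SNAr (addition–elimination) in which the enolate oxygen of the B-ring carbonyl displaces an ortho fluoride activated by the adjacent aroyl carbonyl, closing the pyranone ring and leaving the second fluorine at C5.

**Step 12**
Reactants: 19 5-fluoro-7-[(2-methylbut-3-yn-2-yl)oxy] oxepinoflavone; 20 2-methylbut-3-en-2-ol
Product: 21 5-O-(1,1-dimethylallyl)-7-O-(1,1-dimethylpropargyl) oxepinoflavone
Conditions: 20 (3 equiv), KHMDS (2.5 equiv), THF, 0 °C; then 19, THF–DMF, 0 °C → rt; product kept cold and used at once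
Reagents that add atoms: none
Why: SNAr of the C5 fluoride, activated by the ortho (peri) C4 carbonyl, by the tertiary potassium alkoxide should give the tertiary allyl ether directly; the temperature is kept low because the product is Claisen-labile.

**Step 13**
Reactants: 21 5-O-(1,1-dimethylallyl)-7-O-(1,1-dimethylpropargyl) oxepinoflavone
Product: 24 5-hydroxy-6-prenyl-7,8-(2,2-dimethylpyrano) oxepinoflavone (5-O-demethyl target), via 6-prenyl-5-hydroxy propargyl ether 22 (not isolated), via 8-allenyl-7-phenol 23 (not isolated)
Conditions: PhNEt2 (degassed, Ar), 110 °C until 21 is consumed, then 190 °C; chromatography on Et3N-deactivated silica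
Reagents that add atoms: none
Why: At 110 °C the O5 1,1-dimethylallyl ether should undergo an aromatic Claisen [3,3] shift through a chair transition state to C6, the only ortho carbon open to O5, and amine-assisted tautomerisation of the dienone gives the chelated phenol 22 with a linear prenyl group (allyl inversion) before a Cope drift to C8 can set in. At 190 °C the O7 1,1-dimethylpropargyl ether, now flanked by a substituted C6, shifts [3,3] to C8; the allenyl dienone enolises to 23, a [1,5]-hydrogen shift gives the ortho-quinone methide, and a thermal disrotatory oxa-6π electrocyclisation closes the pyran by forming the O7–CMe2 bond. Both halves are standard chemistry: the Claisen rearrangement of aryl 1,1-dimethylallyl ethers to ortho-prenylphenols and the thermal conversion of aryl 1,1-dimethylpropargyl ethers into 2,2-dimethyl-2H-chromenes. No stereocentre is formed. The selectivity needed is regiochemical (prenyl at C6, pyran across C7–C8); it is secured by the lower barrier of the peri-strained tertiary allyl ether relative to the propargyl ether, enforced by the two temperature stages, so that C6 is occupied before O7 reacts. The basic solvent suppresses ionisation of the tertiary ethers and isomerisation of the oxepine enol ether, which has no [3,3] partner and stays a spectator.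

**Step 14**
Reactants: 24 5-hydroxy-6-prenyl-7,8-(2,2-dimethylpyrano) oxepinoflavone
Product: 25 CNP0192589.0 (5-methoxy-6-prenyl-7,8-(2,2-dimethylpyrano) oxepinoflavone)
Conditions: MeI, K2CO3, DMF, 40 °C
Reagents that add atoms: iodomethane, CI
Why: Williamson O-methylation of the only remaining acidic O–H, the hydrogen-bonded 5-phenol, under basic conditions that leave the enol ether, the chromene and the prenyl group untouched.

**Compound list**
1 | 3,4-dimethoxyphenol | COc1ccc(O)cc1OC | starting material
2 | 2-bromo-4,5-dimethoxyphenol | COc1cc(O)c(Br)cc1OC | intermediate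
3 | ethyl bromoacetate | CCOC(=O)CBr | starting material
4 | ethyl 2-(2-bromo-4,5-dimethoxyphenoxy)acetate | CCOC(=O)COc1cc(OC)c(OC)cc1Br | intermediate
5 | acetone | CC(C)=O | starting material
6 | ethyl 2-(2-bromo-4,5-dimethoxyphenoxy)-3-hydroxy-3-methylbutanoate (racemic) | CCOC(=O)C(Oc1cc(OC)c(OC)cc1Br)C(C)(C)O | intermediate
7 | ethyl 2-(2-bromo-4,5-dimethoxyphenoxy)-3-methyl-3-(methylsulfonyloxy)butanoate (racemic, not isolated) | CCOC(=O)C(Oc1cc(OC)c(OC)cc1Br)C(C)(C)OS(C)(=O)=O | intermediate
8 | ethyl 2-(2-bromo-4,5-dimethoxyphenoxy)-3-methylbut-2-enoate | CCOC(=O)C(Oc1cc(OC)c(OC)cc1Br)=C(C)C | intermediate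
9 | 2-(2-bromo-4,5-dimethoxyphenoxy)-3-methylbut-2-en-1-ol | CC(C)=C(CO)Oc1cc(OC)c(OC)cc1Br | intermediate
10 | 1-bromo-2-[(1-bromo-3-methylbut-2-en-2-yl)oxy]-4,5-dimethoxybenzene | CC(C)=C(CBr)Oc1cc(OC)c(OC)cc1Br | intermediate
11 | N-methoxy-N-methylacetamide | CON(C)C(C)=O | starting material
12 | 4-(2-bromo-4,5-dimethoxyphenoxy)-N-methoxy-N,5-dimethylhex-4-enamide | CON(C)C(=O)CCC(=C(C)C)Oc1cc(OC)c(OC)cc1Br | intermediate
13 | aryllithium from 12 by Br–Li exchange (not isolated) | CON(C)C(=O)CCC(=C(C)C)Oc1cc(OC)c(OC)cc1[Li] | intermediate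
14 | 7,8-dimethoxy-2-(propan-2-ylidene)-3,4-dihydro-1-benzoxepin-5(2H)-one | COc1cc2OC(=C(C)C)CCC(=O)c2cc1OC | intermediate
15 | methyl 2,6-difluoro-4-hydroxybenzoate | COC(=O)c1c(F)cc(O)cc1F | starting material
16 | 3-chloro-3-methylbut-1-yne | CC(C)(Cl)C#C | starting material
17 | methyl 2,6-difluoro-4-[(2-methylbut-3-yn-2-yl)oxy]benzoate | COC(=O)c1c(F)cc(OC(C)(C)C#C)cc1F | intermediate
18 | 4-{2,6-difluoro-4-[(2-methylbut-3-yn-2-yl)oxy]benzoyl}-7,8-dimethoxy-2-(propan-2-ylidene)-3,4-dihydro-1-benzoxepin-5(2H)-one (racemic) | COc1cc2OC(=C(C)C)CC(C(=O)c3c(F)cc(OC(C)(C)C#C)cc3F)C(=O)c2cc1OC | intermediate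
19 | 5-fluoro-7-[(2-methylbut-3-yn-2-yl)oxy] oxepinoflavone | COc1cc2c(cc1OC)-c1oc3cc(OC(C)(C)C#C)cc(F)c3c(=O)c1CC(=C(C)C)O2 | intermediate
20 | 2-methylbut-3-en-2-ol | CC(C)(O)C=C | starting material
21 | 5-O-(1,1-dimethylallyl)-7-O-(1,1-dimethylpropargyl) oxepinoflavone (key-step precursor) | COc1cc2c(cc1OC)-c1oc3cc(OC(C)(C)C#C)cc(OC(C)(C)C=C)c3c(=O)c1CC(=C(C)C)O2 | intermediate
22 | 5-hydroxy-6-(3-methylbut-2-enyl)-7-[(2-methylbut-3-yn-2-yl)oxy] oxepinoflavone (not isolated) | COc1cc2c(cc1OC)-c1oc3cc(OC(C)(C)C#C)c(CC=C(C)C)c(O)c3c(=O)c1CC(=C(C)C)O2 | intermediate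
23 | 5,7-dihydroxy-8-(3-methylbuta-1,2-dienyl)-6-(3-methylbut-2-enyl) oxepinoflavone (not isolated) | COc1cc2c(cc1OC)-c1oc3c(C=C=C(C)C)c(O)c(CC=C(C)C)c(O)c3c(=O)c1CC(=C(C)C)O2 | intermediate
24 | 5-hydroxy-6-prenyl-7,8-(2,2-dimethylpyrano) oxepinoflavone (5-O-demethyl target) | COc1cc2c(cc1OC)-c1oc3c4c(c(CC=C(C)C)c(O)c3c(=O)c1CC(=C(C)C)O2)OC(C)(C)C=C4 | intermediate
25 | CNP0192589.0 | COc1cc2c(cc1OC)-c1oc3c4c(c(CC=C(C)C)c(OC)c3c(=O)c1CC(=C(C)C)O2)OC(C)(C)C=C4 | target

**Totals.** Total step count: 14. Longest linear sequence: 13 steps (steps 1–8, then 10–14); step 9 is the one-step side branch.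

**Steps most likely to fail**

Step 13. The strained O5–CMe2 bond may ionise (loss of the C5 unit) faster than it rearranges, or the propargyl group may shift onto C6 before the allyl group has arrived, which would erode the regiocontrol. The fallback uncouples the two events and closes the pyran by a non-pericyclic reaction. It sets out from 21: a europium-catalysed, chelation-accelerated Claisen rearrangement (Eu(fod)3, CHCl3, 45 °C) should give 22, which is isolated with C6 safely occupied. The propargyl ether of 22 is then cyclised onto C8, the only free A-ring carbon, by gold(I)-catalysed 6-endo hydroarylation (Ph3PAuNTf2, CH2Cl2, rt). This comes back to the route at 24 and makes no new compound.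

Step 12. Addition of the bulky tertiary alkoxide at the peri position may be too slow, so that premature rearrangement of the product or reversible attack at C2 of the pyranone takes over. The fallback sets out from 19. Fluoride is displaced by the primary alkoxide of 2-(methylsulfonyl)ethanol (NaH, DMF, rt) to give the 2-(methylsulfonyl)ethyl ether F1, which loses methyl vinyl sulfone in the same flask (E1cB) to give the 5-hydroxy-7-propargyloxy oxepinoflavone F2. The preformed caesium phenoxide of F2 is then reverse-prenylated by palladium-catalysed decarboxylative allylic etherification with tert-butyl 2-methylbut-3-en-2-yl carbonate F3 (from 20 and Boc2O), using Pd(PPh3)4 in THF at 0 °C; attack at the more substituted allyl terminus gives the tertiary ether. This comes back to the route at 21.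

Step 8. Proton transfer from the α-CH2 of the amide to the aryllithium, or intermolecular addition, may compete with closure of the seven-membered ring. The fallback makes the ring by C–C alkylation instead of acylation and sets out from 9. Double lithiation (n-BuLi, 2.2 equiv, THF, −78 °C) and acetylation with 11 should give 1-{2-[(1-hydroxy-3-methylbut-2-en-2-yl)oxy]-4,5-dimethoxyphenyl}ethanone F4. Appel bromination (CBr4, PPh3, CH2Cl2, 0 °C) gives the allylic bromide F5, and intramolecular enolate C-alkylation (KOtBu, THF, high dilution, 0 °C; 7-exo-tet) comes back to the route at 14.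

**Further compounds**
F0 | step 13 | none | none
F1 | step 12 | 5-O-[2-(methylsulfonyl)ethyl]-7-O-(1,1-dimethylpropargyl) oxepinoflavone (not isolated) | COc1cc2c(cc1OC)-c1oc3cc(OC(C)(C)C#C)cc(OCCS(C)(=O)=O)c3c(=O)c1CC(=C(C)C)O2
F2 | step 12 | 5-hydroxy-7-[(2-methylbut-3-yn-2-yl)oxy] oxepinoflavone | COc1cc2c(cc1OC)-c1oc3cc(OC(C)(C)C#C)cc(O)c3c(=O)c1CC(=C(C)C)O2
F3 | step 12 | tert-butyl 2-methylbut-3-en-2-yl carbonate | CC(C)(C)OC(=O)OC(C)(C)C=C
F4 | step 8 | 1-{2-[(1-hydroxy-3-methylbut-2-en-2-yl)oxy]-4,5-dimethoxyphenyl}ethanone | CC(=O)c1cc(OC)c(OC)cc1OC(CO)=C(C)C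
F5 | step 8 | 1-{2-[(1-bromo-3-methylbut-2-en-2-yl)oxy]-4,5-dimethoxyphenyl}ethanone | CC(=O)c1cc(OC)c(OC)cc1OC(CBr)=C(C)C
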